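**Plan**

Numbering: chromene half O1–C8a, chroman half with primes; "arm" = 2-(4-hydroxyphenyl)ethyl.
The retrosynthesis cuts, in order: the C8–prenyl bond (traced back to an O5 prenyl ether), the O1–C2 and C4–C4a bonds of the chromene pyran (prenal), and then the C7–C8 bond of the chromene-half benzene ring, which opens that ring to an allyl 3,5,7-triketo ester masked as a diketo-dioxinone.
The last cut is possible because this ring is a resorcinol (oxygen on C5 and C8a) in which C6, the carbon carrying the chroman-4'-yl group, sits between oxygenated C5 and arm-bearing C7 and is therefore the central carbon of a β-diketone. The crowded C6–C4' bond is accordingly cut at the diketone stage, between that enol carbon and the C4' cation of a 5'-hydroxychromene.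
Forward: an arm Weinreb amide and acetyl-dioxinone give the diketo-dioxinone. Its C-prenyl analogue is aromatised, annulated with prenal and decarboxylated to the chroman-half chromene (benzene ring, then pyran). The two are joined at C4'. The chromene-half benzene ring is then closed, followed by its pyran and finally the C8 prenyl group.
Stereochemistry: the only stereocentre, C4' (R), is set in the union by a chiral phosphoric acid and is not touched afterwards.

Key step: step 11

The phosphoric acid is defined as the enantiomer that delivers the (4'R)-chroman.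
Abbreviations: TIPS = triisopropylsilyl; TBS = tert-butyldimethylsilyl; prenyl = 3-methylbut-2-en-1-yl; arm(TIPS) = 2-[4-(triisopropylsilyloxy)phenyl]ethyl.

**Route**

Step 1
Reactants: 1 3-(4-hydroxyphenyl)propanoic acid
Product: 2 3-(4-hydroxyphenyl)-N-methoxy-N-methylpropanamide
Conditions: MeNHOMe·HCl, EDC·HCl, HOBt (cat.), N-methylmorpholine, CH2Cl2, 0 to 20 °C
Reagents that add atoms: N,O-dimethylhydroxylamine hydrochloride, CNOC.Cl
Why: Carbodiimide-mediated amide coupling gives the Weinreb amide, the free phenol being tolerated because any aryl ester formed is aminolysed by the hydroxylamine.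

Step 2
Reactants: 2 3-(4-hydroxyphenyl)-N-methoxy-N-methylpropanamide
Product: 3 N-methoxy-N-methyl-3-[4-(triisopropylsilyloxy)phenyl]propanamide
Conditions: i-Pr3SiCl, imidazole, DMF, 20 °C
Reagents that add atoms: triisopropylsilyl chloride, CC(C)[Si](Cl)(C(C)C)C(C)C
Why: Standard silylation of the only hydroxyl, the TIPS ether being chosen because it should withstand the amide bases, carbonate, morpholine and heat met later and is cleaved by fluoride at the end.

Step 3
Reactants: 4 2,2,6-trimethyl-4H-1,3-dioxin-4-one; 5 acetyl chloride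
Product: 6 2,2-dimethyl-6-(2-oxopropyl)-4H-1,3-dioxin-4-one
Conditions: LiN(SiMe3)2, THF, −78 °C; then 5; aq. NH4Cl (4 and base in twofold excess over 5)
Reagents that add atoms: none
Why: The lithium dienolate of the dioxinone is C-acylated at the 6-methyl carbon (vinylogous Claisen-type acylation), the excess enolate taking up the proton of the more acidic product.

Step 4
Reactants: 6 2,2-dimethyl-6-(2-oxopropyl)-4H-1,3-dioxin-4-one; 3 N-methoxy-N-methyl-3-[4-(triisopropylsilyloxy)phenyl]propanamide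
Product: 7 6-{2,4-dioxo-6-[4-(triisopropylsilyloxy)phenyl]hexyl}-2,2-dimethyl-4H-1,3-dioxin-4-one
Conditions: LiN(i-Pr)2 (2.2 equiv), THF, −78 °C; then 3, −78 to −40 °C; aq. NH4Cl
Reagents that add atoms: none
Why: Claisen condensation of the ketone dianion at its terminal carbanion with the Weinreb amide (Weinreb ketone synthesis), whose chelated tetrahedral intermediate releases the 1,3-diketone only on quench and so prevents proton transfer and over-addition.

Step 5
Reactants: 6 2,2-dimethyl-6-(2-oxopropyl)-4H-1,3-dioxin-4-one; 8 prenyl bromide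
Product: 9 2,2-dimethyl-6-(6-methyl-2-oxohept-5-en-1-yl)-4H-1,3-dioxin-4-one
Conditions: LiN(i-Pr)2 (2.2 equiv), THF, −78 °C; then 8, −78 to −20 °C; aq. NH4Cl
Reagents that add atoms: none
Why: Alkylation of the β-dicarbonyl dianion at the terminal, less stabilised carbanion with an allylic bromide (dianion γ-alkylation) extends the methyl ketone by one prenyl group.

Step 6
Reactants: 9 2,2-dimethyl-6-(6-methyl-2-oxohept-5-en-1-yl)-4H-1,3-dioxin-4-one; 3 N-methoxy-N-methyl-3-[4-(triisopropylsilyloxy)phenyl]propanamide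
Product: 10 2,2-dimethyl-6-{3-prenyl-2,4-dioxo-6-[4-(triisopropylsilyloxy)phenyl]hexyl}-4H-1,3-dioxin-4-one (racemic at the diketone carbon)
Conditions: LiN(i-Pr)2 (2.2 equiv), THF, −78 °C; then 3, −78 to −30 °C; aq. NH4Cl
Reagents that add atoms: none
Why: The same dianion Claisen condensation with the Weinreb amide, now at the secondary carbanion, places the prenyl group on the central carbon of the new 1,3-diketone with no ambiguity of site.

Step 7
Reactants: 10 C-prenyl diketo-dioxinone; 11 allyl alcohol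
Product: 13 allyl 2,4-dihydroxy-5-prenyl-6-[arm(TIPS)]benzoate, via triketo allyl ester 12 (not isolated)
Conditions: 11 (3 equiv), toluene, 110 °C; concentrate; Cs2CO3, THF, 20 °C; then AcOH
Reagents that add atoms: none
Why: Thermal cycloreversion of the dioxinone, capture of the acylketene by allyl alcohol and carbonate-mediated aldol condensation of the ester-activated methylene onto the arm ketone with dehydration give the resorcylate with the prenyl carbon between a hydroxyl and the arm, which also rehearses the key step on a simple substrate.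

Step 8
Reactants: 13 allyl 2,4-dihydroxy-5-prenyl-6-[arm(TIPS)]benzoate; 14 3-methylbut-2-enal (prenal)
Product: 15 allyl 5-hydroxy-2,2-dimethyl-8-prenyl-7-[arm(TIPS)]-2H-chromene-6-carboxylate
Conditions: 14, ethylenediammonium diacetate (10 mol%), toluene, 110 °C
Reagents that add atoms: none
Why: Amine-salt-catalysed chromene annulation (Knoevenagel-type condensation at the only free ring carbon, then oxa-6π electrocyclisation) closes through the hydroxyl next to the prenyl group because the other hydroxyl is held in the hydrogen bond to the ester, as is known for 2,4-dihydroxyaryl carbonyl compounds.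

Step 9
Reactants: 15 allyl 5-hydroxy-2,2-dimethyl-8-prenyl-7-[arm(TIPS)]-2H-chromene-6-carboxylate
Product: 17 2,2-dimethyl-8-prenyl-7-[arm(TIPS)]-2H-chromen-5-ol, via chromene acid 16 (not isolated)
Conditions: Pd(PPh3)4 (5 mol%), morpholine, THF, 20 °C; aq. citric acid wash; then DMF, 120 °C
Reagents that add atoms: none
Why: Tsuji–Trost deallylation with zerovalent palladium and morpholine as allyl acceptor frees a salicylic-type acid that, with an ortho hydroxyl and a para ring oxygen, should lose CO2 on warming by ipso-protonation (thermal decarboxylation of a β-resorcylic acid).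

Step 10
Reactants: 17 2,2-dimethyl-8-prenyl-7-[arm(TIPS)]-2H-chromen-5-ol; 7 6-{2,4-dioxo-6-[4-(triisopropylsilyloxy)phenyl]hexyl}-2,2-dimethyl-4H-1,3-dioxin-4-one
Product: 19 6-{3-[(4R)-5-(TBS-oxy)-2,2-dimethyl-8-prenyl-7-[arm(TIPS)]chroman-4-yl]-2,4-dioxo-6-[4-(triisopropylsilyloxy)phenyl]hexyl}-2,2-dimethyl-4H-1,3-dioxin-4-one (epimers at the diketone carbon), via phenol adduct 18 (not isolated)
Conditions: TRIP [3,3'-bis(2,4,6-triisopropylphenyl)-1,1'-binaphthyl-2,2'-diyl hydrogen phosphate] (10 mol%, whichever enantiomer leads to the 4'R series), 7 (1.5 equiv), slow addition of 17, toluene, 4 Å sieves, 0 °C; then imidazole, t-BuMe2SiCl, CH2Cl2, 0 °C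
Reagents that add atoms: tert-butyldimethylsilyl chloride, CC(C)(C)[Si](C)(C)Cl
Why: Proposed new method: the phosphoric acid should protonate C3' of the 5'-hydroxychromene to give a contact ion pair of the ortho-quinone methide (cation at C4' stabilised by O1', the ortho O5'–H and the para alkyl group), and the central enol carbon of the chelated β-diketone, held by a hydrogen bond to the phosphoryl oxygen, should add to one face of C4' and set the (R)-centre under catalyst control, after which the phenol is capped at once as its TBS ether so that it can neither add to a ketone nor reopen the new bond; the closest known reactions are the chiral-phosphoric-acid-catalysed conjugate addition of β-diketones to ortho-quinone methides generated from ortho-hydroxybenzyl alcohols and the acid-catalysed Markovnikov hydroalkylation of styrenes with 1,3-diketones.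

Step 11
Reactants: 19 chromanyl diketo-dioxinone (TBS ether); 11 allyl alcohol
Product: 21 allyl 2,4-dihydroxy-5-[(4R)-5-(TBS-oxy)-2,2-dimethyl-8-prenyl-7-[arm(TIPS)]chroman-4-yl]-6-[arm(TIPS)]benzoate, via chromanyl triketo allyl ester 20 (not isolated)
Conditions: 11 (5 equiv), toluene, 110 °C; concentrate; Cs2CO3, THF, 20 °C; then AcOH
Reagents that add atoms: none
Why: At 110 °C the dioxinone undergoes cycloreversion to acetone and an acylketene, which allyl alcohol intercepts to give the open-chain 3,5,7-triketo ester 20; carbonate then generates the enolate of the ester-activated methylene C2, which adds to the arm ketone C7, and loss of water with enolisation of the two remaining ketones delivers the arene. The closest known reaction is the dioxinone thermolysis, alcohol trapping and aldol aromatisation of 3,5,7-triketo esters to β-resorcylates. The single ring formed, the benzene ring of the chromene half, closes by a 6-(enolexo)-exo-trig aldol addition that makes the C7–C8 bond. No stereocentre is created, and C4' keeps the configuration set in step 10 because it bears no acidic hydrogen and, with O5' silylated, has no retro-addition path under mild base. The step needs capture of the ketene by the alcohol ahead of O-acylation by the diketone enol, which the excess of allyl alcohol should secure, and it needs aldol rather than Claisen closure, which follows because attack of the chroman-bearing carbon on the ester would leave that carbon quaternary and the ring unable to become aromatic, so only the aldol pathway is drained by aromatisation.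

Step 12
Reactants: 21 allyl resorcylate carrying the chroman
Product: 23 4-[(4R)-5-(TBS-oxy)-2,2-dimethyl-8-prenyl-7-[arm(TIPS)]chroman-4-yl]-5-[arm(TIPS)]benzene-1,3-diol, via resorcylic acid 22 (not isolated)
Conditions: Pd(PPh3)4 (5 mol%), morpholine, THF, 20 °C; aq. citric acid wash; then DMF, 120 °C
Reagents that add atoms: none
Why: Tsuji–Trost deallylation followed by thermal decarboxylation of the 2,4-dihydroxybenzoic acid, as in step 9, clears C8 without touching the silyl ethers, the prenyl group or the stereocentre.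

Step 13
Reactants: 23 resorcinol carrying the chroman; 14 3-methylbut-2-enal (prenal)
Product: 24 6-[(4R)-5-(TBS-oxy)-2,2-dimethyl-8-prenyl-7-[arm(TIPS)]chroman-4-yl]-2,2-dimethyl-7-[arm(TIPS)]-2H-chromen-5-ol
Conditions: 14, ethylenediammonium diacetate (20 mol%), toluene, 110 °C
Reagents that add atoms: none
Why: Chromene annulation of a resorcinol with prenal (Knoevenagel-type condensation, then oxa-6π electrocyclisation) should take place at C4a between the two hydroxyls, as with 5-alkylresorcinols, and close through O8a because closure through O5 would press the gem-dimethyl pyran against the chroman-4'-yl group on C6.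

Step 14
Reactants: 24 chromene phenol; 8 prenyl bromide
Product: 25 6-[(4R)-5-(TBS-oxy)-2,2-dimethyl-8-prenyl-7-[arm(TIPS)]chroman-4-yl]-2,2-dimethyl-5-(prenyloxy)-7-[arm(TIPS)]-2H-chromene
Conditions: 8, K2CO3, acetone, 56 °C
Reagents that add atoms: none
Why: Williamson etherification of the only free hydroxyl, the hindered O5–H, with a reactive allylic bromide under carbonate conditions that should leave the silyl ethers intact.

Step 15
Reactants: 25 O5-prenyl ether
Product: 26 6-[(4R)-5-(TBS-oxy)-2,2-dimethyl-8-prenyl-7-[arm(TIPS)]chroman-4-yl]-2,2-dimethyl-8-prenyl-7-[arm(TIPS)]-2H-chromen-5-ol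
Conditions: N,N-diethylaniline, 190 °C, sealed tube, degassed
Reagents that add atoms: none
Why: para-Claisen–Cope rearrangement, in which the [3,3] shift to the substituted ortho carbon C4a gives a dienone that cannot enolise and passes the allyl unit on by a second [3,3] shift to the free para carbon C8, the two inversions returning an unrearranged prenyl group before tautomerisation to the phenol.

Step 16
Reactants: 26 tris-silyl ether of the target
Product: 27 6-[(4R)-5-hydroxy-7-[2-(4-hydroxyphenyl)ethyl]-2,2-dimethyl-8-prenylchroman-4-yl]-7-[2-(4-hydroxyphenyl)ethyl]-2,2-dimethyl-8-prenyl-2H-chromen-5-ol (CNP0103951.1)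
Conditions: Bu4NF, AcOH, THF, 0 °C
Reagents that add atoms: none
Why: Fluoride cleavage of the three aryl silyl ethers, buffered with acetic acid so that the electron-rich phenoxides are not exposed to air as free anions, should give the target with C4' untouched.

**Compound list**

1 | 3-(4-hydroxyphenyl)propanoic acid | OC(=O)CCc1ccc(O)cc1 | starting material
2 | 3-(4-hydroxyphenyl)-N-methoxy-N-methylpropanamide | CON(C)C(=O)CCc1ccc(O)cc1 | intermediate
3 | N-methoxy-N-methyl-3-[4-(triisopropylsilyloxy)phenyl]propanamide | CON(C)C(=O)CCc1ccc(O[Si](C(C)C)(C(C)C)C(C)C)cc1 | intermediate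
4 | 2,2,6-trimethyl-4H-1,3-dioxin-4-one | CC1=CC(=O)OC(C)(C)O1 | starting material
5 | acetyl chloride | CC(Cl)=O | starting material
6 | 2,2-dimethyl-6-(2-oxopropyl)-4H-1,3-dioxin-4-one | CC(=O)CC1=CC(=O)OC(C)(C)O1 | intermediate
7 | 6-{2,4-dioxo-6-[4-(triisopropylsilyloxy)phenyl]hexyl}-2,2-dimethyl-4H-1,3-dioxin-4-one | CC1(C)OC(=O)C=C(CC(=O)CC(=O)CCc2ccc(O[Si](C(C)C)(C(C)C)C(C)C)cc2)O1 | intermediate
8 | prenyl bromide (1-bromo-3-methylbut-2-ene) | CC(C)=CCBr | starting material
9 | 2,2-dimethyl-6-(6-methyl-2-oxohept-5-en-1-yl)-4H-1,3-dioxin-4-one | CC(C)=CCCC(=O)CC1=CC(=O)OC(C)(C)O1 | intermediate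
10 | 2,2-dimethyl-6-{3-prenyl-2,4-dioxo-6-[4-(triisopropylsilyloxy)phenyl]hexyl}-4H-1,3-dioxin-4-one | CC(C)=CCC(C(=O)CC1=CC(=O)OC(C)(C)O1)C(=O)CCc1ccc(O[Si](C(C)C)(C(C)C)C(C)C)cc1 | intermediate
11 | allyl alcohol | C=CCO | starting material
12 | allyl 6-prenyl-3,5,7-trioxo-9-[4-(triisopropylsilyloxy)phenyl]nonanoate | C=CCOC(=O)CC(=O)CC(=O)C(CC=C(C)C)C(=O)CCc1ccc(O[Si](C(C)C)(C(C)C)C(C)C)cc1 | intermediate
13 | allyl 2,4-dihydroxy-5-prenyl-6-[arm(TIPS)]benzoate | C=CCOC(=O)c1c(O)cc(O)c(CC=C(C)C)c1CCc1ccc(O[Si](C(C)C)(C(C)C)C(C)C)cc1 | intermediate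
14 | 3-methylbut-2-enal (prenal) | CC(C)=CC=O | starting material
15 | allyl 5-hydroxy-2,2-dimethyl-8-prenyl-7-[arm(TIPS)]-2H-chromene-6-carboxylate | C=CCOC(=O)c1c(O)c2C=CC(C)(C)Oc2c(CC=C(C)C)c1CCc1ccc(O[Si](C(C)C)(C(C)C)C(C)C)cc1 | intermediate
16 | 5-hydroxy-2,2-dimethyl-8-prenyl-7-[arm(TIPS)]-2H-chromene-6-carboxylic acid | OC(=O)c1c(O)c2C=CC(C)(C)Oc2c(CC=C(C)C)c1CCc1ccc(O[Si](C(C)C)(C(C)C)C(C)C)cc1 | intermediate
17 | 2,2-dimethyl-8-prenyl-7-[arm(TIPS)]-2H-chromen-5-ol | Oc1cc(CCc2ccc(O[Si](C(C)C)(C(C)C)C(C)C)cc2)c(CC=C(C)C)c2OC(C)(C)C=Cc12 | intermediate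
18 | 6-{3-[(4R)-5-hydroxy-2,2-dimethyl-8-prenyl-7-[arm(TIPS)]chroman-4-yl]-2,4-dioxo-6-[4-(triisopropylsilyloxy)phenyl]hexyl}-2,2-dimethyl-4H-1,3-dioxin-4-one | CC1(C)OC(=O)C=C(CC(=O)C([C@H]2CC(C)(C)Oc3c(CC=C(C)C)c(CCc4ccc(O[Si](C(C)C)(C(C)C)C(C)C)cc4)cc(O)c32)C(=O)CCc2ccc(O[Si](C(C)C)(C(C)C)C(C)C)cc2)O1 | intermediate
19 | 6-{3-[(4R)-5-(TBS-oxy)-2,2-dimethyl-8-prenyl-7-[arm(TIPS)]chroman-4-yl]-2,4-dioxo-6-[4-(triisopropylsilyloxy)phenyl]hexyl}-2,2-dimethyl-4H-1,3-dioxin-4-one | CC1(C)OC(=O)C=C(CC(=O)C([C@H]2CC(C)(C)Oc3c(CC=C(C)C)c(CCc4ccc(O[Si](C(C)C)(C(C)C)C(C)C)cc4)cc(O[Si](C)(C)C(C)(C)C)c32)C(=O)CCc2ccc(O[Si](C(C)C)(C(C)C)C(C)C)cc2)O1 | intermediate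
20 | allyl 6-[(4R)-5-(TBS-oxy)-2,2-dimethyl-8-prenyl-7-[arm(TIPS)]chroman-4-yl]-3,5,7-trioxo-9-[4-(triisopropylsilyloxy)phenyl]nonanoate | C=CCOC(=O)CC(=O)CC(=O)C([C@H]1CC(C)(C)Oc2c(CC=C(C)C)c(CCc3ccc(O[Si](C(C)C)(C(C)C)C(C)C)cc3)cc(O[Si](C)(C)C(C)(C)C)c21)C(=O)CCc1ccc(O[Si](C(C)C)(C(C)C)C(C)C)cc1 | intermediate
21 | allyl 2,4-dihydroxy-5-[(4R)-5-(TBS-oxy)-2,2-dimethyl-8-prenyl-7-[arm(TIPS)]chroman-4-yl]-6-[arm(TIPS)]benzoate | C=CCOC(=O)c1c(CCc2ccc(O[Si](C(C)C)(C(C)C)C(C)C)cc2)c([C@H]2CC(C)(C)Oc3c(CC=C(C)C)c(CCc4ccc(O[Si](C(C)C)(C(C)C)C(C)C)cc4)cc(O[Si](C)(C)C(C)(C)C)c32)c(O)cc1O | intermediate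
22 | 2,4-dihydroxy-5-[(4R)-5-(TBS-oxy)-2,2-dimethyl-8-prenyl-7-[arm(TIPS)]chroman-4-yl]-6-[arm(TIPS)]benzoic acid | OC(=O)c1c(CCc2ccc(O[Si](C(C)C)(C(C)C)C(C)C)cc2)c([C@H]2CC(C)(C)Oc3c(CC=C(C)C)c(CCc4ccc(O[Si](C(C)C)(C(C)C)C(C)C)cc4)cc(O[Si](C)(C)C(C)(C)C)c32)c(O)cc1O | intermediate
23 | 4-[(4R)-5-(TBS-oxy)-2,2-dimethyl-8-prenyl-7-[arm(TIPS)]chroman-4-yl]-5-[arm(TIPS)]benzene-1,3-diol | Oc1cc(O)c([C@H]2CC(C)(C)Oc3c(CC=C(C)C)c(CCc4ccc(O[Si](C(C)C)(C(C)C)C(C)C)cc4)cc(O[Si](C)(C)C(C)(C)C)c32)c(CCc2ccc(O[Si](C(C)C)(C(C)C)C(C)C)cc2)c1 | intermediate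
24 | 6-[(4R)-5-(TBS-oxy)-2,2-dimethyl-8-prenyl-7-[arm(TIPS)]chroman-4-yl]-2,2-dimethyl-7-[arm(TIPS)]-2H-chromen-5-ol | Oc1c([C@H]2CC(C)(C)Oc3c(CC=C(C)C)c(CCc4ccc(O[Si](C(C)C)(C(C)C)C(C)C)cc4)cc(O[Si](C)(C)C(C)(C)C)c32)c(CCc2ccc(O[Si](C(C)C)(C(C)C)C(C)C)cc2)cc2OC(C)(C)C=Cc12 | intermediate
25 | 6-[(4R)-5-(TBS-oxy)-2,2-dimethyl-8-prenyl-7-[arm(TIPS)]chroman-4-yl]-2,2-dimethyl-5-(prenyloxy)-7-[arm(TIPS)]-2H-chromene | CC(C)=CCOc1c([C@H]2CC(C)(C)Oc3c(CC=C(C)C)c(CCc4ccc(O[Si](C(C)C)(C(C)C)C(C)C)cc4)cc(O[Si](C)(C)C(C)(C)C)c32)c(CCc2ccc(O[Si](C(C)C)(C(C)C)C(C)C)cc2)cc2OC(C)(C)C=Cc12 | intermediate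
26 | 6-[(4R)-5-(TBS-oxy)-2,2-dimethyl-8-prenyl-7-[arm(TIPS)]chroman-4-yl]-2,2-dimethyl-8-prenyl-7-[arm(TIPS)]-2H-chromen-5-ol | CC(C)=CCc1c(CCc2ccc(O[Si](C(C)C)(C(C)C)C(C)C)cc2)c([C@H]2CC(C)(C)Oc3c(CC=C(C)C)c(CCc4ccc(O[Si](C(C)C)(C(C)C)C(C)C)cc4)cc(O[Si](C)(C)C(C)(C)C)c32)c(O)c2c1OC(C)(C)C=C2 | intermediate
27 | 6-[(4R)-5-hydroxy-7-[2-(4-hydroxyphenyl)ethyl]-2,2-dimethyl-8-prenylchroman-4-yl]-7-[2-(4-hydroxyphenyl)ethyl]-2,2-dimethyl-8-prenyl-2H-chromen-5-ol | CC(C)=CCc1c(CCc2ccc(O)cc2)c([C@H]2CC(C)(C)Oc3c(CC=C(C)C)c(CCc4ccc(O)cc4)cc(O)c32)c(O)c2c1OC(C)(C)C=C2 | target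

**Step count and risks**

Total step count: 16. Longest linear sequence: 13 steps (4 → 6 → 9 → 10 → 13 → 15 → 17 → 19 → 21 → 23 → 24 → 25 → 26 → 27; steps 3 and 5 to 16).

Steps most likely to fail:

Step 10 (the union). Ionisation of the chromene by the phosphoric acid may be slow or reversible, so that enantiomeric purity is eroded. The cation may also be captured by a second chromene molecule instead of the diketone enol, or the free phenol may add to a ketone before it is silylated. The fallback gives up catalyst control and uses known reactions only. It sets out from 17 and 7, which are joined by the Bi(OTf)3-catalysed Markovnikov hydroalkylation of the styrene-type double bond with the 1,3-diketone (CH2Cl2, 0 °C) to give the racemic phenol adduct F1. Silylation (t-BuMe2SiCl, imidazole) gives the racemic TBS ether F2. The conditions of step 11 convert it by way of the racemic triketo allyl ester F3 into the racemic allyl resorcylate F4, in which the diketone epimers have vanished. F4 is resolved by preparative HPLC on a chiral stationary phase, and the (R)-enantiomer is compound 21, where the route is rejoined.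

Step 13 (chromene annulation). Site selectivity may be poor: the intermediate quinone methide may close through O5, or the condensation may start at C8. The fallback keeps the ester as a blocking group for C8 and uses its hydrogen bond to tell the hydroxyls apart. It sets out from 21, whose non-chelated O5–H alone should be alkylated by 8 (K2CO3, acetone) to give the O5-prenyl ether F5. Condensation of the remaining, ester-chelated O8a–H with 14 under PhB(OH)2 and AcOH in toluene at 110 °C (ortho-specific chromene synthesis by way of the aryl boronate) can involve only C4a and O8a and should give the chromene ester F6. Pd(PPh3)4 and morpholine free the chromene acid F7, and Ag2CO3-catalysed protodecarboxylation (DMSO, 120 °C) should give 25, where the route is rejoined.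

Step 15 (para-Claisen–Cope). The crowded ortho-dienone may fragment with loss of isoprene and return the phenol, the allyl unit may fail to reach C8, or silyl groups may be lost at 190 °C. The fallback replaces the sigmatropic route by cross-coupling. It sets out from 24, which is brominated at low temperature (N-bromosuccinimide, CH2Cl2, −78 °C) at C8, the only unsubstituted position of the free phenol ring, to give the 8-bromo phenol F8. Stille coupling of F8 with tributyl(3-methylbut-2-en-1-yl)stannane (Pd(PPh3)4, DMF, 80 °C) should give 26, where the route is rejoined.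

**Further compounds**

F1 | step 10 | racemic 6-{3-[5-hydroxy-2,2-dimethyl-8-prenyl-7-[arm(TIPS)]chroman-4-yl]-2,4-dioxo-6-[4-(triisopropylsilyloxy)phenyl]hexyl}-2,2-dimethyl-4H-1,3-dioxin-4-one | CC1(C)OC(=O)C=C(CC(=O)C(C2CC(C)(C)Oc3c(CC=C(C)C)c(CCc4ccc(O[Si](C(C)C)(C(C)C)C(C)C)cc4)cc(O)c32)C(=O)CCc2ccc(O[Si](C(C)C)(C(C)C)C(C)C)cc2)O1
F2 | step 10 | racemic TBS ether of F1 | CC1(C)OC(=O)C=C(CC(=O)C(C2CC(C)(C)Oc3c(CC=C(C)C)c(CCc4ccc(O[Si](C(C)C)(C(C)C)C(C)C)cc4)cc(O[Si](C)(C)C(C)(C)C)c32)C(=O)CCc2ccc(O[Si](C(C)C)(C(C)C)C(C)C)cc2)O1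
F3 | step 10 | racemic allyl 6-[5-(TBS-oxy)-2,2-dimethyl-8-prenyl-7-[arm(TIPS)]chroman-4-yl]-3,5,7-trioxo-9-[4-(triisopropylsilyloxy)phenyl]nonanoate | C=CCOC(=O)CC(=O)CC(=O)C(C1CC(C)(C)Oc2c(CC=C(C)C)c(CCc3ccc(O[Si](C(C)C)(C(C)C)C(C)C)cc3)cc(O[Si](C)(C)C(C)(C)C)c21)C(=O)CCc1ccc(O[Si](C(C)C)(C(C)C)C(C)C)cc1
F4 | step 10 | racemic allyl 2,4-dihydroxy-5-[5-(TBS-oxy)-2,2-dimethyl-8-prenyl-7-[arm(TIPS)]chroman-4-yl]-6-[arm(TIPS)]benzoate | C=CCOC(=O)c1c(CCc2ccc(O[Si](C(C)C)(C(C)C)C(C)C)cc2)c(C2CC(C)(C)Oc3c(CC=C(C)C)c(CCc4ccc(O[Si](C(C)C)(C(C)C)C(C)C)cc4)cc(O[Si](C)(C)C(C)(C)C)c32)c(O)cc1O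
F5 | step 13 | allyl 2-hydroxy-4-(prenyloxy)-5-[(4R)-5-(TBS-oxy)-2,2-dimethyl-8-prenyl-7-[arm(TIPS)]chroman-4-yl]-6-[arm(TIPS)]benzoate | C=CCOC(=O)c1c(CCc2ccc(O[Si](C(C)C)(C(C)C)C(C)C)cc2)c([C@H]2CC(C)(C)Oc3c(CC=C(C)C)c(CCc4ccc(O[Si](C(C)C)(C(C)C)C(C)C)cc4)cc(O[Si](C)(C)C(C)(C)C)c32)c(OCC=C(C)C)cc1O
F6 | step 13 | allyl 6-[(4R)-5-(TBS-oxy)-2,2-dimethyl-8-prenyl-7-[arm(TIPS)]chroman-4-yl]-2,2-dimethyl-5-(prenyloxy)-7-[arm(TIPS)]-2H-chromene-8-carboxylate | C=CCOC(=O)c1c(CCc2ccc(O[Si](C(C)C)(C(C)C)C(C)C)cc2)c([C@H]2CC(C)(C)Oc3c(CC=C(C)C)c(CCc4ccc(O[Si](C(C)C)(C(C)C)C(C)C)cc4)cc(O[Si](C)(C)C(C)(C)C)c32)c(OCC=C(C)C)c2C=CC(C)(C)Oc12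
F7 | step 13 | 6-[(4R)-5-(TBS-oxy)-2,2-dimethyl-8-prenyl-7-[arm(TIPS)]chroman-4-yl]-2,2-dimethyl-5-(prenyloxy)-7-[arm(TIPS)]-2H-chromene-8-carboxylic acid | OC(=O)c1c(CCc2ccc(O[Si](C(C)C)(C(C)C)C(C)C)cc2)c([C@H]2CC(C)(C)Oc3c(CC=C(C)C)c(CCc4ccc(O[Si](C(C)C)(C(C)C)C(C)C)cc4)cc(O[Si](C)(C)C(C)(C)C)c32)c(OCC=C(C)C)c2C=CC(C)(C)Oc12
F8 | step 15 | 8-bromo-6-[(4R)-5-(TBS-oxy)-2,2-dimethyl-8-prenyl-7-[arm(TIPS)]chroman-4-yl]-2,2-dimethyl-7-[arm(TIPS)]-2H-chromen-5-ol | Oc1c([C@H]2CC(C)(C)Oc3c(CC=C(C)C)c(CCc4ccc(O[Si](C(C)C)(C(C)C)C(C)C)cc4)cc(O[Si](C)(C)C(C)(C)C)c32)c(CCc2ccc(O[Si](C(C)C)(C(C)C)C(C)C)cc2)c(Br)c2OC(C)(C)C=Cc12
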